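**Assumption (remark on the chemistry):** 2-hydroxy-3,4-dimethoxybenzaldehyde, propiolic acid and 3,5-bis(benzyloxy)phenol are taken as commercial. The three phenols of the target (O5, O7, O4') are carried as benzyl ethers and the three methyl ethers are in place from the start.

## Structural features

The target is a flavone: a benzopyran-4-one (ring A fused to ring C through C4a–C8a) that carries ring B on C2 through the C2–C1' bond; it has no stereocentre. Ring A has the phloroglucinol pattern, with O1 on C8a and hydroxyls on C5 and C7 all meta to one another, and C4a, which bears the C4 carbonyl, lies between C8a and C5. Ring B is pentasubstituted with four contiguous oxygens (C2' to C5'); only the C4' oxygen is free, flanked by the methoxy groups on C3' and C5', so three hydroxyls (C5, C7, C4') must be kept apart from three methyl ethers throughout. Fragile points are the 4-pyranone (C2=C3–C4=O), which is opened by hard nucleophiles and can be reduced, the methyl ethers, which rule out Lewis-acid ether cleavage at the end, and the electron-rich free phenols, which oxidise easily and are best set free last. The real difficulty is the regiochemically unambiguous building of ring C onto ring A (carbonyl carbon on C4a beside the C5 oxygen, O1 on C8a), together with a ring B in which C1' and four oxygens each hold a defined place. The key step exploits the vicinal pair C8a–O1 / C4a–C4(=O) of ring A beside the C5 oxygen: an aryne across C8a≡C4a with an alkoxy group on C5 is polarised so that an oxygen nucleophile enters at C8a and the acyl carbon is taken up at C4a. In one sentence, the route closes ring C by inserting 3,5-bis(benzyloxy)benzyne into the carboxyl C–O bond of an arylpropiolic acid and letting the phenoxide so formed add to the alkyne.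

## Logic of the disconnections

**17 back to 16.** The three O–CH2Ph bonds on O5, O7 and O4' are cut. This is the only place where hydroxyls and methyl ethers are told apart, and one hydrogenolysis frees all three phenols at the very end. The forward step must cleave benzyl ethers without reducing C2=C3 or C4=O.

**16 back to 13 and 8 (through 14 and 15).** Three bonds of ring C are cut: O1–C8a, C4–C4a and O1–C2. Ring A then becomes a symmetrical 3,5-dioxygenated aryne and everything else (C2, C3, C4, the carbonyl oxygen, O1 and ring B) comes from one alkynoic acid. The forward step must put oxygen on the aryne carbon remote from the alkoxy group, move the acyl group to the neighbouring carbon before the aryl anion is protonated, and close ring C in the 6-endo mode.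

**8 back to 6 and 7.** The C1'–C(sp) bond is cut. All three carbons of C2/C3/C4 are bought in 7, and ring B is reduced to an aryl iodide. The forward coupling must keep the carboxyl group.

**6 back to 5, and 5 back to 3 (through 4).** The O–CH3 bond on the C5' oxygen is cut, and the C5'–O bond is traced back to a formyl group. The aldehyde carbon of the starting material thus serves as a latent oxygen, and the C5' methoxy group is distinguished from the C4' oxygen by timing alone. The forward oxidation must migrate the aryl group and leave the C–I bond alone.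

**3 back to 2, and 2 back to 1.** The O4'–benzyl bond and the C1'–I bond are cut. In 1 the free hydroxyl is the future O4'; it directs iodine to its para position, which is C1', and is then marked with benzyl. The forward iodination must go para to the hydroxyl and not ortho to the formyl group.

**13 back to 10, and 10 back to 9 (through 11 and 12).** The O–S and C–Si bonds, then the C–Br bond, are cut. The aryne precursor is reduced to a symmetrical commercial phenol. The forward bromination must go ortho to the hydroxyl (C2, equivalent to C6) and not between the two benzyloxy groups (C4).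

## Other disconnections considered

**Alternative 1:** (the first that comes to mind) Baker–Venkataraman route, cutting C2–C3 and O1–C2. Ring A would enter as ketone A1 and ring B as acid A2 (from 6 by iodine–lithium exchange and CO2). O-Aroylation would give ester A3, a base-induced 1,5 O-to-C acyl shift the diketone A4, and acid cyclodehydration 16. The chosen plan is preferred for three reasons:
- ring C costs three operations here against one;
- A1 needs a selective double benzylation of its trihydroxy parent, whereas the aryne route starts from a symmetrical phenol and lets the aryne polarisation place the acyl group;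
- A2 costs the same number of steps as 8, so nothing is saved on ring B.

This is also the route most chemists would draw first.

**Alternative 2:** three-component carbonylative annulation, cutting C4–C4a, C3–C4 and O1–C2. Iodophenol A5, carbon monoxide and terminal alkyne A6 would be joined by a zerovalent palladium catalyst in Et2NH to give 15 in the flask and then 16. The chosen plan is preferred for three reasons:
- oxidative addition would have to occur at an iodine flanked by a hydroxyl and a benzyloxy group on a very electron-rich ring, and CO insertion would have to outrun direct alkynylation;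
- A6 costs two steps from 6 where 8 costs one;
- the regiochemistry of ring A would still rest on an ortho-halogenation of 9, so toxic gas and a metal are added without a gain in steps.

**Alternative 3:** biomimetic polyketide folding, cutting C4a–C8a of ring A and O1–C2. Ester A7 would aroylate the terminal carbon of the polyanion of triketo ester A8 to give the tetraketo ester A9. A Claisen condensation of C6 onto the ester carbon would fold A9 into the acylphloroglucinol A10, and cyclodehydration and hydrogenolysis would finish the synthesis. The chosen plan is preferred for three reasons: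
- ring A is an unsubstituted, symmetrically oxygenated phloroglucinol that can be bought, so the key step would be spent on the easy ring;
- A9 has several enolisable sites with competing aldol (C2 onto C7) and pyranone closures;
- the linear preparation of A8 and A9 is longer than the two-step aryne precursor.

Key step: step 8

## Route

Step 1
Reactants: 1 2-hydroxy-3,4-dimethoxybenzaldehyde
Product: 2 2-hydroxy-5-iodo-3,4-dimethoxybenzaldehyde
Conditions: NIS, TFA (cat.), MeCN, 0 °C to rt
Reagents that add atoms: N-iodosuccinimide, O=C1CCC(=O)N1I
Why: Electrophilic aromatic iodination; C5 is para to the free hydroxyl, ortho to the C4 methoxy group and meta to the formyl group, whereas C6 is ortho to the formyl group and meta to the hydroxyl, so all directing effects should point to C5.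

Step 2
Reactants: 2 2-hydroxy-5-iodo-3,4-dimethoxybenzaldehyde
Product: 3 2-(benzyloxy)-5-iodo-3,4-dimethoxybenzaldehyde
Conditions: BnBr, K2CO3, DMF, 60 °C
Reagents that add atoms: benzyl bromide, BrCc1ccccc1
Why: Williamson ether synthesis on the only phenol; the benzyl group marks the future O4' for release in the last step.

Step 3
Reactants: 3 2-(benzyloxy)-5-iodo-3,4-dimethoxybenzaldehyde
Product: 5 2-(benzyloxy)-5-iodo-3,4-dimethoxyphenol, via aryl formate 4 (not isolated)
Conditions: mCPBA, CH2Cl2, 0 °C to rt; then K2CO3, MeOH, rt
Reagents that add atoms: 3-chloroperoxybenzoic acid, OOC(=O)c1cccc(Cl)c1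
Why: Baeyer–Villiger (Dakin-type) oxidation; the aryl group, with alkoxy groups ortho and para to the formyl carbon, should migrate in preference to hydride, and the formate is cleaved by methanolysis; the aldehyde should react with the peracid faster than the aryl iodide in the absence of strong acid.

Step 4
Reactants: 5 2-(benzyloxy)-5-iodo-3,4-dimethoxyphenol
Product: 6 2-(benzyloxy)-5-iodo-1,3,4-trimethoxybenzene
Conditions: MeI, K2CO3, acetone, reflux
Reagents that add atoms: iodomethane, CI
Why: Williamson O-methylation of the only free phenol installs the C5' methoxy group.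

Step 5
Reactants: 6 2-(benzyloxy)-5-iodo-1,3,4-trimethoxybenzene; 7 propiolic acid
Product: 8 3-[4-(benzyloxy)-2,3,5-trimethoxyphenyl]prop-2-ynoic acid
Conditions: Pd(PPh3)4 (5 mol %), DBU, DMSO, 35 °C; then aq. HCl
Reagents that add atoms: none
Why: Copper-free Sonogashira coupling of an aryl iodide with propiolic acid; at this temperature the carboxylate should be kept, since decarboxylative coupling needs much more heat.

Step 6
Reactants: 9 3,5-bis(benzyloxy)phenol
Product: 10 3,5-bis(benzyloxy)-2-bromophenol
Conditions: NBS (1.0 equiv), CH2Cl2, −78 °C to rt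
Reagents that add atoms: N-bromosuccinimide, O=C1CCC(=O)N1Br
Why: Electrophilic bromination of a phenol; the two equivalent positions ortho to the hydroxyl (C2, C6) should be favoured over C4, which is crowded between two benzyloxy groups, and low temperature with one equivalent limits double bromination.

Step 7
Reactants: 10 3,5-bis(benzyloxy)-2-bromophenol
Product: 13 3,5-bis(benzyloxy)-2-(trimethylsilyl)phenyl trifluoromethanesulfonate, via silyl ether 11 (not isolated), via lithium silylphenolate 12 (not isolated)
Conditions: HMDS, THF, 70 °C, then evaporation; n-BuLi, THF, −100 °C to −80 °C; Tf2O, −100 °C to rt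
Reagents that add atoms: hexamethyldisilazane, C[Si](C)(C)N[Si](C)(C)C; trifluoromethanesulfonic anhydride, O=S(=O)(OS(=O)(=O)C(F)(F)F)C(F)(F)F
Why: O-Silylation, bromine–lithium exchange and retro-Brook 1,3 O-to-C silyl shift put silicon on C2, and the lithium phenolate is trapped as the triflate; this is the standard entry to ortho-silylaryl triflates, and exchange at −100 °C should be faster than benzylic deprotonation.

Step 8
Reactants: 13 3,5-bis(benzyloxy)-2-(trimethylsilyl)phenyl trifluoromethanesulfonate (1.5 equiv); 8 3-[4-(benzyloxy)-2,3,5-trimethoxyphenyl]prop-2-ynoic acid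
Product: 16 5,7-bis(benzyloxy)-2-[4-(benzyloxy)-2,3,5-trimethoxyphenyl]-4H-chromen-4-one, via aryne 14 (not isolated), via ynone 15 (not isolated)
Conditions: CsF (4 equiv), THF, 125 °C, sealed tube
Reagents that add atoms: none
Why: Fluoride attack on silicon expels triflate from 13 to give aryne 14; the cesium carboxylate of 8 adds through oxygen to the aryne carbon remote from the C3 benzyloxy group (future C8a), because this is the more linear, more electrophilic end of the distorted triple bond and the attack leaves the aryl anion on the carbon next to the inductively withdrawing C–O bond (future C4a). The aryl anion attacks the neighbouring ester carbonyl (4-exo-trig) and the benzoxetene alkoxide opens with release of the phenoxide, a 1,3 O-to-C acyl shift of the anionic Fries type that gives the cesium phenoxide of ynone 15. The closest known reaction type is the insertion of arynes into the carboxyl C–O bond of carboxylic acids to give ortho-hydroxyaryl ketones, which with alk-2-ynoic acids runs on to chromones. Ring C then closes by 6-endo-dig oxa-Michael addition of the phenoxide oxygen to the ynone β-carbon (future C2) and protonation at C3; no stereocentre is formed. Three selectivities are needed: the site of attack on the aryne, set by the C3 benzyloxy group (the C5 benzyloxy group, para to the anionic carbon, has only a weak inductive influence); acyl transfer before protonation of the aryl anion, favoured by aprotic THF, excess CsF that holds the acid as its carboxylate, and heat; and 6-endo over 5-exo closure, favoured because the phenoxide adds to the electrophilic β-carbon of a conjugated ynone with no π-acidic metal present. Benzyl ethers, methyl ethers and the aryl–alkyne bond are inert to CsF in THF.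

Step 9
Reactants: 16 5,7-bis(benzyloxy)-2-[4-(benzyloxy)-2,3,5-trimethoxyphenyl]-4H-chromen-4-one
Product: 17 5,7,4'-trihydroxy-2',3',5'-trimethoxyflavone (5,7-dihydroxy-2-(4-hydroxy-2,3,5-trimethoxyphenyl)-4H-chromen-4-one)
Conditions: H2 (1 atm), 10% Pd/C, EtOAc–MeOH, rt
Reagents that add atoms: none
Why: Catalytic hydrogenolysis of three benzyl ethers; the vinylogous-ester double bond C2=C3 of a flavone is reduced much more slowly than benzyl C–O bonds are cleaved, and methyl ethers are untouched.

## Compound list

1 | 2-hydroxy-3,4-dimethoxybenzaldehyde | O=Cc1ccc(OC)c(OC)c1O | starting material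
2 | 2-hydroxy-5-iodo-3,4-dimethoxybenzaldehyde | O=Cc1cc(I)c(OC)c(OC)c1O | intermediate
3 | 2-(benzyloxy)-5-iodo-3,4-dimethoxybenzaldehyde | O=Cc1cc(I)c(OC)c(OC)c1OCc1ccccc1 | intermediate
4 | 2-(benzyloxy)-5-iodo-3,4-dimethoxyphenyl formate | O=COc1cc(I)c(OC)c(OC)c1OCc1ccccc1 | intermediate (not isolated)
5 | 2-(benzyloxy)-5-iodo-3,4-dimethoxyphenol | Oc1cc(I)c(OC)c(OC)c1OCc1ccccc1 | intermediate
6 | 2-(benzyloxy)-5-iodo-1,3,4-trimethoxybenzene | COc1cc(I)c(OC)c(OC)c1OCc1ccccc1 | intermediate
7 | propiolic acid (prop-2-ynoic acid) | C#CC(=O)O | starting material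
8 | 3-[4-(benzyloxy)-2,3,5-trimethoxyphenyl]prop-2-ynoic acid | COc1cc(C#CC(=O)O)c(OC)c(OC)c1OCc1ccccc1 | intermediate
9 | 3,5-bis(benzyloxy)phenol | Oc1cc(OCc2ccccc2)cc(OCc2ccccc2)c1 | starting material
10 | 3,5-bis(benzyloxy)-2-bromophenol | Oc1cc(OCc2ccccc2)cc(OCc2ccccc2)c1Br | intermediate
11 | [3,5-bis(benzyloxy)-2-bromophenoxy]trimethylsilane | C[Si](C)(C)Oc1cc(OCc2ccccc2)cc(OCc2ccccc2)c1Br | intermediate (not isolated)
12 | lithium 3,5-bis(benzyloxy)-2-(trimethylsilyl)phenolate | [Li+].[O-]c1cc(OCc2ccccc2)cc(OCc2ccccc2)c1[Si](C)(C)C | intermediate (not isolated)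
13 | 3,5-bis(benzyloxy)-2-(trimethylsilyl)phenyl trifluoromethanesulfonate | C[Si](C)(C)c1c(OS(=O)(=O)C(F)(F)F)cc(OCc2ccccc2)cc1OCc1ccccc1 | intermediate
14 | 3,5-bis(benzyloxy)benzyne (3,5-bis(benzyloxy)-1,2-didehydrobenzene) | C1#CC(OCc2ccccc2)=CC(OCc2ccccc2)=C1 | intermediate (not isolated)
15 | 1-[2,4-bis(benzyloxy)-6-hydroxyphenyl]-3-[4-(benzyloxy)-2,3,5-trimethoxyphenyl]prop-2-yn-1-one (formed as its cesium phenoxide) | COc1cc(C#CC(=O)c2c(O)cc(OCc3ccccc3)cc2OCc2ccccc2)c(OC)c(OC)c1OCc1ccccc1 | intermediate (not isolated)
16 | 5,7-bis(benzyloxy)-2-[4-(benzyloxy)-2,3,5-trimethoxyphenyl]-4H-chromen-4-one | COc1cc(-c2cc(=O)c3c(OCc4ccccc4)cc(OCc4ccccc4)cc3o2)c(OC)c(OC)c1OCc1ccccc1 | intermediate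
17 | 5,7,4'-trihydroxy-2',3',5'-trimethoxyflavone | COc1cc(-c2cc(=O)c3c(O)cc(O)cc3o2)c(OC)c(OC)c1O | target

## Step count and least certain steps

Total step count: 9. Longest linear sequence: 7 steps (steps 1, 2, 3, 4, 5, 8, 9); the aryne precursor is a two-step side branch (steps 6, 7).

**Step 8 (key step).** The most likely failure is protonation of the ortho-acyloxyaryl anion before the acyl shift, which stops the sequence at simple O-arylation of the carboxylate. This is possible because the acid itself and the bifluoride formed from it are proton sources. Thermal loss of CO2 from the propiolate at 125 °C, or partial 5-exo closure of the phenoxide, could also lower the outcome.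

Fallback (sets out from 10 and 8, returns at 16): the C4–C4a bond would be made by acyl substitution with a preformed aryllithium in place of the aryne. Bromophenol 10 would be protected with chloromethyl methyl ether and i-Pr2NEt as 1,5-bis(benzyloxy)-2-bromo-3-(methoxymethoxy)benzene F1. Acid 8 would be condensed with N,O-dimethylhydroxylamine hydrochloride (EDC, DMAP, CH2Cl2) to 3-[4-(benzyloxy)-2,3,5-trimethoxyphenyl]-N-methoxy-N-methylprop-2-ynamide F2. Bromine–lithium exchange on F1 (n-BuLi, THF, −78 °C) and acylation of the aryllithium by F2 should give 1-[2,4-bis(benzyloxy)-6-(methoxymethoxy)phenyl]-3-[4-(benzyloxy)-2,3,5-trimethoxyphenyl]prop-2-yn-1-one F3. HCl in MeOH at 50 °C would remove the acetal, and the liberated phenol 15 would close under the same conditions to 16.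

**Step 6.** Bromination may also occur at C4 between the two benzyloxy groups, or twice, because all three free ring positions are strongly activated; the wrong isomer cannot lead to the aryne precursor.

Fallback (sets out from 9, returns at 13, bypassing steps 6 and 7): directed ortho-metalation in place of electrophilic substitution. Isopropyl isocyanate (Et3N cat., CH2Cl2) would give 3,5-bis(benzyloxy)phenyl N-isopropylcarbamate F4. Transient N-silylation (TMSOTf, TMEDA), lithiation at the position shared by the carbamate and a benzyloxy group (n-BuLi, TMEDA, Et2O, −78 °C) and quenching with TMSCl would give 3,5-bis(benzyloxy)-2-(trimethylsilyl)phenyl N-isopropylcarbamate F5. Cleavage with Et2NH and DBU in MeCN would give 3,5-bis(benzyloxy)-2-(trimethylsilyl)phenol F6, which PhNTf2 would convert into 13.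

**Step 5.** Loss of CO2 from the arylpropiolate under palladium and base, or a second, decarboxylative arylation of the product, may erode the acid, because the ring is electron-rich and the coupling of a hindered, ortho-substituted iodide is slow.

Fallback (sets out from 6, returns at 8): the carboxyl carbon would be brought in as CO2 and not with the alkyne. Sonogashira coupling of 6 with ethynyltrimethylsilane (Pd(PPh3)2Cl2, CuI, Et3N, 50 °C) should give {[4-(benzyloxy)-2,3,5-trimethoxyphenyl]ethynyl}trimethylsilane F7. Fluoride-mediated desilylative carboxylation (CsF, CO2 1 atm, DMSO, rt; aq. HCl) would then give 8.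

**Step 3.** The peracid may oxidise the electron-rich aryl iodide at iodine (to trivalent iodine species) in competition with the Baeyer–Villiger reaction, or hydride may migrate in place of the aryl group and give the benzoic acid.

Fallback (sets out from 1, returns at 6): bromine, which peracids do not oxidise, would stand in for iodine until the oxidation is past. NBS on 1 should give 5-bromo-2-hydroxy-3,4-dimethoxybenzaldehyde F8 (same para direction by the hydroxyl). Benzylation would give 2-(benzyloxy)-5-bromo-3,4-dimethoxybenzaldehyde F9. Baeyer–Villiger oxidation would give 2-(benzyloxy)-5-bromo-3,4-dimethoxyphenyl formate F10, and its methanolysis 2-(benzyloxy)-5-bromo-3,4-dimethoxyphenol F11. Methylation would give 2-(benzyloxy)-5-bromo-1,3,4-trimethoxybenzene F12. A copper-catalysed aromatic Finkelstein exchange (CuI, NaI, N,N'-dimethylethylenediamine, dioxane, 110 °C) would convert F12 into 6.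

## Further compounds

F1 | step 8 | 1,5-bis(benzyloxy)-2-bromo-3-(methoxymethoxy)benzene | COCOc1cc(OCc2ccccc2)cc(OCc2ccccc2)c1Br
F2 | step 8 | 3-[4-(benzyloxy)-2,3,5-trimethoxyphenyl]-N-methoxy-N-methylprop-2-ynamide | COc1cc(C#CC(=O)N(C)OC)c(OC)c(OC)c1OCc1ccccc1
F3 | step 8 | 1-[2,4-bis(benzyloxy)-6-(methoxymethoxy)phenyl]-3-[4-(benzyloxy)-2,3,5-trimethoxyphenyl]prop-2-yn-1-one | COCOc1cc(OCc2ccccc2)cc(OCc2ccccc2)c1C(=O)C#Cc1cc(OC)c(OCc2ccccc2)c(OC)c1OC
F4 | step 6 | 3,5-bis(benzyloxy)phenyl N-isopropylcarbamate | CC(C)NC(=O)Oc1cc(OCc2ccccc2)cc(OCc2ccccc2)c1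
F5 | step 6 | 3,5-bis(benzyloxy)-2-(trimethylsilyl)phenyl N-isopropylcarbamate | CC(C)NC(=O)Oc1cc(OCc2ccccc2)cc(OCc2ccccc2)c1[Si](C)(C)C
F6 | step 6 | 3,5-bis(benzyloxy)-2-(trimethylsilyl)phenol | Oc1cc(OCc2ccccc2)cc(OCc2ccccc2)c1[Si](C)(C)C
F7 | step 5 | {[4-(benzyloxy)-2,3,5-trimethoxyphenyl]ethynyl}trimethylsilane | COc1cc(C#C[Si](C)(C)C)c(OC)c(OC)c1OCc1ccccc1
F8 | step 3 | 5-bromo-2-hydroxy-3,4-dimethoxybenzaldehyde | O=Cc1cc(Br)c(OC)c(OC)c1O
F9 | step 3 | 2-(benzyloxy)-5-bromo-3,4-dimethoxybenzaldehyde | O=Cc1cc(Br)c(OC)c(OC)c1OCc1ccccc1
F10 | step 3 | 2-(benzyloxy)-5-bromo-3,4-dimethoxyphenyl formate | O=COc1cc(Br)c(OC)c(OC)c1OCc1ccccc1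
F11 | step 3 | 2-(benzyloxy)-5-bromo-3,4-dimethoxyphenol | Oc1cc(Br)c(OC)c(OC)c1OCc1ccccc1
F12 | step 3 | 2-(benzyloxy)-5-bromo-1,3,4-trimethoxybenzene | COc1cc(Br)c(OC)c(OC)c1OCc1ccccc1
A1 | alternative 1 | 1-[2,4-bis(benzyloxy)-6-hydroxyphenyl]ethan-1-one | CC(=O)c1c(O)cc(OCc2ccccc2)cc1OCc1ccccc1
A2 | alternative 1 | 4-(benzyloxy)-2,3,5-trimethoxybenzoic acid | COc1cc(C(=O)O)c(OC)c(OC)c1OCc1ccccc1
A3 | alternative 1 | 2-acetyl-3,5-bis(benzyloxy)phenyl 4-(benzyloxy)-2,3,5-trimethoxybenzoate | COc1cc(C(=O)Oc2cc(OCc3ccccc3)cc(OCc3ccccc3)c2C(C)=O)c(OC)c(OC)c1OCc1ccccc1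
A4 | alternative 1 | 1-[2,4-bis(benzyloxy)-6-hydroxyphenyl]-3-[4-(benzyloxy)-2,3,5-trimethoxyphenyl]propane-1,3-dione | COc1cc(C(=O)CC(=O)c2c(O)cc(OCc3ccccc3)cc2OCc2ccccc2)c(OC)c(OC)c1OCc1ccccc1
A5 | alternative 2 | 3,5-bis(benzyloxy)-2-iodophenol | Oc1cc(OCc2ccccc2)cc(OCc2ccccc2)c1I
A6 | alternative 2 | 2-(benzyloxy)-5-ethynyl-1,3,4-trimethoxybenzene | COc1cc(C#C)c(OC)c(OC)c1OCc1ccccc1
A7 | alternative 3 | methyl 4-(benzyloxy)-2,3,5-trimethoxybenzoate | COC(=O)c1cc(OC)c(OCc2ccccc2)c(OC)c1OC
A8 | alternative 3 | methyl 3,5,7-trioxooctanoate | COC(=O)CC(=O)CC(=O)CC(C)=O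
A9 | alternative 3 | methyl 9-[4-(benzyloxy)-2,3,5-trimethoxyphenyl]-3,5,7,9-tetraoxononanoate | COC(=O)CC(=O)CC(=O)CC(=O)CC(=O)c1cc(OC)c(OCc2ccccc2)c(OC)c1OC
A10 | alternative 3 | 1-[4-(benzyloxy)-2,3,5-trimethoxyphenyl]-3-(2,4,6-trihydroxyphenyl)propane-1,3-dione | COc1cc(C(=O)CC(=O)c2c(O)cc(O)cc2O)c(OC)c(OC)c1OCc1ccccc1
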